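Cuts, in retrosynthetic order: C4–C4a (aryl ketone bond of flavanone ring C), O1–C2 (benzylic aryl ether), C2–C3 (bond from the ring B aldehyde carbon to the two-carbon chain) and C5'–C6'' (biaryl bond between ring B and the apigenin unit).
Enabling feature: ring A carries its three oxygens (O1 on C8a, 5-O, 7-O) in a 1,3,5-array. In an open 3,5-bis(benzyloxy)phenyl ether the two carbons next to the ether oxygen, the future C4a and C8, are therefore identical by symmetry, and each lies ortho or para to all three oxygens, so ring C can be closed last with only one possible constitution.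
Forward order: a 6-iodoapigenin tribenzyl ether is joined to the boronate of protected 3-bromo-4,5-dihydroxybenzaldehyde. The aldehyde carbon (C2) is extended by C3–C4 with tert-butyl diazoacetate, ring A is attached through O1, and ring C is the only ring built.
Stereochemistry: C2, the only stereocentre, is set as the (R)-carbinol by Ru/(R,R)-TsDPEN transfer hydrogenation of the β-keto ester and turned into (S) by Mitsunobu inversion.
Protecting groups: acetates on the catechol keep ring B electron-poor, so the benzylic C2–O bond should not ionise. All other phenols are benzyl ethers, so the end game is neutral hydrogenolysis followed by cold acid methanolysis, and no base touches the flavanone.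

Key step: step 13

Assumption: the C5'–C6'' axis has three ortho oxygen substituents and one ortho hydrogen and is taken to rotate freely at room temperature, so C2 is the only stereogenic element, as the SMILES implies.
Conventions: flavanone atoms are O1 to C8a and ring B atoms C1' to C6'. The apigenin unit is double-primed and its phenyl ring triple-primed. Ar = 3,4-diacetoxy-5-{5,7-bis(benzyloxy)-2-[4-(benzyloxy)phenyl]-4-oxo-4H-chromen-6-yl}phenyl.

Step 1
Reactants: 1 apigenin (5,7-dihydroxy-2-(4-hydroxyphenyl)-4H-chromen-4-one)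
Product: 2 7-(benzyloxy)-2-[4-(benzyloxy)phenyl]-5-hydroxy-4H-chromen-4-one
Conditions: BnBr (2.2 equiv), K2CO3, DMF, rt
Reagents that add atoms: benzyl bromide, BrCc1ccccc1
Why: Williamson etherification in which the acidic 7''- and 4'''-hydroxyls react, whereas the 5''-hydroxyl, locked in a hydrogen bond to the C4'' carbonyl, should stay free at this stoichiometry and temperature.

Step 2
Reactants: 2 7-(benzyloxy)-2-[4-(benzyloxy)phenyl]-5-hydroxy-4H-chromen-4-one
Product: 3 7-(benzyloxy)-2-[4-(benzyloxy)phenyl]-5-hydroxy-6-iodo-4H-chromen-4-one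
Conditions: BnMe3N·ICl2 (1.1 equiv), CaCO3, CH2Cl2/MeOH, rt
Reagents that add atoms: benzyltrimethylammonium dichloroiodate, C[N+](C)(C)Cc1ccccc1.Cl[I-]Cl
Why: Electrophilic aromatic iodination, for which 5-hydroxy-7-alkoxyflavones are known to react at the carbon ortho to the free chelated hydroxyl (C6'') rather than at C8'', with CaCO3 taking up the HCl.

Step 3
Reactants: 3 7-(benzyloxy)-2-[4-(benzyloxy)phenyl]-5-hydroxy-6-iodo-4H-chromen-4-one
Product: 4 5,7-bis(benzyloxy)-2-[4-(benzyloxy)phenyl]-6-iodo-4H-chromen-4-one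
Conditions: BnBr (1.5 equiv), K2CO3, DMF, 70 °C
Reagents that add atoms: benzyl bromide, BrCc1ccccc1
Why: Williamson etherification at higher temperature overcomes the chelation and the flanking iodine and removes the last acidic OH, which would otherwise compete as a nucleophile in step 11.

Step 4
Reactants: 5 3-bromo-4,5-dihydroxybenzaldehyde
Product: 6 3-bromo-4,5-bis(methoxymethoxy)benzaldehyde
Conditions: MOMCl (3 equiv), i-Pr2NEt, CH2Cl2, 0 °C to rt
Reagents that add atoms: chloromethyl methyl ether, COCCl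
Why: O-alkylation to two methoxymethyl acetals, which withstand the basic palladium steps and, unlike benzyl ethers, can later be removed by acid without hydrogenating the aldehyde or touching the benzyl ethers of the apigenin unit.

Step 5
Reactants: 6 3-bromo-4,5-bis(methoxymethoxy)benzaldehyde
Product: 7 3,4-bis(methoxymethoxy)-5-(4,4,5,5-tetramethyl-1,3,2-dioxaborolan-2-yl)benzaldehyde
Conditions: B2pin2, PdCl2(dppf) (3 mol %), KOAc, 1,4-dioxane, 90 °C
Reagents that add atoms: bis(pinacolato)diboron, CC1(C)OB(OC1(C)C)B1OC(C)(C)C(C)(C)O1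
Why: Miyaura borylation of an aryl bromide, which tolerates the aldehyde and the acetals and places boron on the less hindered coupling partner.

Step 6
Reactants: 4 5,7-bis(benzyloxy)-2-[4-(benzyloxy)phenyl]-6-iodo-4H-chromen-4-one; 7 3,4-bis(methoxymethoxy)-5-(4,4,5,5-tetramethyl-1,3,2-dioxaborolan-2-yl)benzaldehyde
Product: 8 3-{5,7-bis(benzyloxy)-2-[4-(benzyloxy)phenyl]-4-oxo-4H-chromen-6-yl}-4,5-bis(methoxymethoxy)benzaldehyde
Conditions: Pd(OAc)2 (5 mol %), SPhos (2-dicyclohexylphosphino-2',6'-dimethoxybiphenyl, 10 mol %), K3PO4, toluene/H2O, 90 °C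
Reagents that add atoms: none
Why: Suzuki–Miyaura coupling forming C5'–C6''; the C–I bond adds readily to zerovalent palladium, the bulky electron-rich biarylphosphine is designed for biaryls with three ortho substituents, and a 2,6-dialkoxyarylboron reagent prone to protodeboronation is avoided.

Step 7
Reactants: 8 3-{5,7-bis(benzyloxy)-2-[4-(benzyloxy)phenyl]-4-oxo-4H-chromen-6-yl}-4,5-bis(methoxymethoxy)benzaldehyde
Product: 9 3-{5,7-bis(benzyloxy)-2-[4-(benzyloxy)phenyl]-4-oxo-4H-chromen-6-yl}-4,5-dihydroxybenzaldehyde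
Conditions: 3 M aq HCl, THF/i-PrOH, 40 °C
Reagents that add atoms: none
Why: Acid hydrolysis of the aryl methoxymethyl acetals, under which aryl benzyl ethers, the chromenone and the aldehyde should persist.

Step 8
Reactants: 9 3-{5,7-bis(benzyloxy)-2-[4-(benzyloxy)phenyl]-4-oxo-4H-chromen-6-yl}-4,5-dihydroxybenzaldehyde
Product: 10 Ar–CHO (3-{5,7-bis(benzyloxy)-2-[4-(benzyloxy)phenyl]-4-oxo-4H-chromen-6-yl}-5-formyl-1,2-phenylene diacetate)
Conditions: Ac2O, pyridine, DMAP (cat.), CH2Cl2, 0 °C to rt
Reagents that add atoms: acetic anhydride, CC(=O)OC(C)=O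
Why: DMAP-catalysed O-acylation gives the catechol diacetate, which from here on makes ring B electron-poor, the property on which steps 11 to 13 depend.

Step 9
Reactants: 10 Ar–CHO; 11 tert-butyl diazoacetate
Product: 12 tert-butyl 3-Ar-3-oxopropanoate
Conditions: SnCl2 (20 mol %), CH2Cl2, rt
Reagents that add atoms: none
Why: Roskamp homologation: the diazo carbon adds to the SnCl2-activated aldehyde (C2–C3 bond) and a 1,2-hydride shift with loss of N2 gives the β-keto ester under neutral conditions that spare the acetates, hydride rather than aryl migration being favoured by the electron-poor ring.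

Step 10
Reactants: 12 tert-butyl 3-Ar-3-oxopropanoate
Product: 13 tert-butyl (R)-3-Ar-3-hydroxypropanoate
Conditions: RuCl(p-cymene)[(R,R)-TsDPEN] (2 mol %), HCO2H/Et3N (5:2), CH2Cl2, 30 °C
Reagents that add atoms: none
Why: Noyori–Ikariya asymmetric transfer hydrogenation: the (R,R)-catalyst passes hydride and proton to the aryl ketone through the six-membered transition state in which the aryl ring sits under the p-cymene ligand, which should give the (R)-carbinol at the future C2, while the acidic, alcohol-free medium spares acetates, benzyl ethers, the tert-butyl ester and the chromenone.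

Step 11
Reactants: 13 tert-butyl (R)-3-Ar-3-hydroxypropanoate; 14 3,5-bis(benzyloxy)phenol
Product: 15 tert-butyl (S)-3-Ar-3-[3,5-bis(benzyloxy)phenoxy]propanoate
Conditions: PPh3, DIAD, toluene, 0 °C
Reagents that add atoms: none
Why: Mitsunobu etherification forming O1–C2: the phenol displaces the alcohol activated in situ by PPh3/DIAD in an SN2 process with inversion, (R) to (S), because the electron-poor ring B and the β-ester disfavour a benzylic cation, and the bulky tert-butyl ester, the apolar solvent and the low temperature are chosen to suppress β-elimination.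

Step 12
Reactants: 15 tert-butyl (S)-3-Ar-3-[3,5-bis(benzyloxy)phenoxy]propanoate
Product: 17 (S)-3-Ar-3-[3,5-bis(benzyloxy)phenoxy]propanoic acid, via trimethylsilyl ester 16 (not isolated)
Conditions: TMSOTf, 2,6-lutidine, CH2Cl2, 0 °C; then aq NaH2PO4 work-up
Reagents that add atoms: trimethylsilyl trifluoromethanesulfonate, C[Si](C)(C)OS(=O)(=O)C(F)(F)F (its silyl group is found in 16 only)
Why: Silyl triflate mediated cleavage of a tert-butyl ester: O-silylation triggers loss of the tert-butyl group as 2-methylpropene, which the buffered medium does not reprotonate, so the nucleophilic phloroglucinol ring should escape tert-butylation, the acetates, benzyl ethers and C2–O bond are not exposed to free strong acid, and the silyl ester is hydrolysed on aqueous work-up.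

Step 13
Reactants: 17 (S)-3-Ar-3-[3,5-bis(benzyloxy)phenoxy]propanoic acid
Product: 19 (2S)-5,7-bis(benzyloxy)-2-Ar-chroman-4-one, via mixed trifluoroacetic anhydride 18 (not isolated)
Conditions: (CF3CO)2O (1.2 equiv), CH2Cl2, 0 °C
Reagents that add atoms: trifluoroacetic anhydride, O=C(OC(=O)C(F)(F)F)C(F)(F)F (its trifluoroacetyl group is found in 18 only)
Why: The anhydride converts the acid into 18, whose acyl carbon, as such or after ionisation to the acylium ion, is attacked by the carbon of the 3,5-bis(benzyloxy)phenoxy ring that lies ortho to the ether oxygen and para to a benzyloxy group, and proton loss from the arenium ion gives the aryl ketone and the C4–C4a bond. The closest known reaction type is the intramolecular Friedel–Crafts acylation of 3-aryloxypropanoic acids to chroman-4-ones. Ring C closes as a six-membered ring by 6-exo-trig attack on the acyl carbon, the carbon para to the ether oxygen being out of reach of the three-atom tether. No stereocentre is made, and C2 should be retained because none of its bonds takes part, no base is present for β-elimination, and heterolysis of the benzylic C2–O bond is opposed by the 3'- and 4'-acetoxy groups, the chromenone substituent on ring B and the adjacent acyl chain. Regioselectivity needs no control, since the two ortho carbons are interchanged by rotation about the O–aryl bond, and chemoselectivity rests on this ring being the only arene with three donor oxygens and no acyl group, so a small excess of anhydride at 0 °C should suffice and leave benzyl ethers and acetates alone. Once formed, the ketone deactivates ring A against trifluoroacetylation.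

Step 14
Reactants: 19 (2S)-5,7-bis(benzyloxy)-2-Ar-chroman-4-one
Product: 20 (2S)-2-{3,4-diacetoxy-5-[5,7-dihydroxy-2-(4-hydroxyphenyl)-4-oxo-4H-chromen-6-yl]phenyl}-5,7-dihydroxychroman-4-one
Conditions: H2 (1 atm), 10% Pd/C, THF/EtOAc, rt
Reagents that add atoms: none
Why: Heterogeneous catalytic hydrogenolysis of five primary benzyl aryl ethers in a neutral medium; the endocyclic C2–O1 bond is secondary, part of a vinylogous ester and attached to the still acetylated electron-poor ring B, so it should be cleaved far more slowly, as should the chromenone double bond be reduced.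

Step 15
Reactants: 20 (2S)-2-{3,4-diacetoxy-5-[5,7-dihydroxy-2-(4-hydroxyphenyl)-4-oxo-4H-chromen-6-yl]phenyl}-5,7-dihydroxychroman-4-one
Product: 21 (2S)-2-{3,4-dihydroxy-5-[5,7-dihydroxy-2-(4-hydroxyphenyl)-4-oxo-4H-chromen-6-yl]phenyl}-5,7-dihydroxychroman-4-one (CNP0176432.1)
Conditions: HCl (1.25 M in MeOH), 0 °C to rt; evaporation below 30 °C
Reagents that add atoms: none
Why: Acid-catalysed transesterification of the two aryl acetates to volatile methyl acetate; flavanones open to chalcones and racemise under base, especially once the 4'-hydroxyl para to C2 is free, whereas cold dilute acid should leave C2 untouched and everything except the target can be evaporated.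

Compound list
1 | apigenin | O=c1cc(-c2ccc(O)cc2)oc2cc(O)cc(O)c12 | starting material
2 | 7-(benzyloxy)-2-[4-(benzyloxy)phenyl]-5-hydroxy-4H-chromen-4-one | O=c1cc(-c2ccc(OCc3ccccc3)cc2)oc2cc(OCc3ccccc3)cc(O)c12 | intermediate
3 | 7-(benzyloxy)-2-[4-(benzyloxy)phenyl]-5-hydroxy-6-iodo-4H-chromen-4-one | Ic1c(OCc2ccccc2)cc2oc(-c3ccc(OCc4ccccc4)cc3)cc(=O)c2c1O | intermediate
4 | 5,7-bis(benzyloxy)-2-[4-(benzyloxy)phenyl]-6-iodo-4H-chromen-4-one | Ic1c(OCc2ccccc2)cc2oc(-c3ccc(OCc4ccccc4)cc3)cc(=O)c2c1OCc1ccccc1 | intermediate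
5 | 3-bromo-4,5-dihydroxybenzaldehyde | O=Cc1cc(O)c(O)c(Br)c1 | starting material
6 | 3-bromo-4,5-bis(methoxymethoxy)benzaldehyde | O=Cc1cc(OCOC)c(OCOC)c(Br)c1 | intermediate
7 | 3,4-bis(methoxymethoxy)-5-(4,4,5,5-tetramethyl-1,3,2-dioxaborolan-2-yl)benzaldehyde | O=Cc1cc(OCOC)c(OCOC)c(B2OC(C)(C)C(C)(C)O2)c1 | intermediate
8 | 3-{5,7-bis(benzyloxy)-2-[4-(benzyloxy)phenyl]-4-oxo-4H-chromen-6-yl}-4,5-bis(methoxymethoxy)benzaldehyde | O=Cc1cc(OCOC)c(OCOC)c(-c2c(OCc3ccccc3)cc3oc(-c4ccc(OCc5ccccc5)cc4)cc(=O)c3c2OCc2ccccc2)c1 | intermediate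
9 | 3-{5,7-bis(benzyloxy)-2-[4-(benzyloxy)phenyl]-4-oxo-4H-chromen-6-yl}-4,5-dihydroxybenzaldehyde | O=Cc1cc(O)c(O)c(-c2c(OCc3ccccc3)cc3oc(-c4ccc(OCc5ccccc5)cc4)cc(=O)c3c2OCc2ccccc2)c1 | intermediate
10 | Ar–CHO, 3-{5,7-bis(benzyloxy)-2-[4-(benzyloxy)phenyl]-4-oxo-4H-chromen-6-yl}-5-formyl-1,2-phenylene diacetate | O=Cc1cc(OC(C)=O)c(OC(C)=O)c(-c2c(OCc3ccccc3)cc3oc(-c4ccc(OCc5ccccc5)cc4)cc(=O)c3c2OCc2ccccc2)c1 | intermediate
11 | tert-butyl diazoacetate | CC(C)(C)OC(=O)C=[N+]=[N-] | starting material
12 | tert-butyl 3-Ar-3-oxopropanoate | CC(C)(C)OC(=O)CC(=O)c1cc(OC(C)=O)c(OC(C)=O)c(-c2c(OCc3ccccc3)cc3oc(-c4ccc(OCc5ccccc5)cc4)cc(=O)c3c2OCc2ccccc2)c1 | intermediate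
13 | tert-butyl (R)-3-Ar-3-hydroxypropanoate | CC(C)(C)OC(=O)C[C@@H](O)c1cc(OC(C)=O)c(OC(C)=O)c(-c2c(OCc3ccccc3)cc3oc(-c4ccc(OCc5ccccc5)cc4)cc(=O)c3c2OCc2ccccc2)c1 | intermediate
14 | 3,5-bis(benzyloxy)phenol | Oc1cc(OCc2ccccc2)cc(OCc2ccccc2)c1 | starting material
15 | tert-butyl (S)-3-Ar-3-[3,5-bis(benzyloxy)phenoxy]propanoate | CC(C)(C)OC(=O)C[C@@H](c1cc(OC(C)=O)c(OC(C)=O)c(-c2c(OCc3ccccc3)cc3oc(-c4ccc(OCc5ccccc5)cc4)cc(=O)c3c2OCc2ccccc2)c1)Oc1cc(OCc2ccccc2)cc(OCc2ccccc2)c1 | intermediate
16 | trimethylsilyl (S)-3-Ar-3-[3,5-bis(benzyloxy)phenoxy]propanoate | C[Si](C)(C)OC(=O)C[C@@H](c1cc(OC(C)=O)c(OC(C)=O)c(-c2c(OCc3ccccc3)cc3oc(-c4ccc(OCc5ccccc5)cc4)cc(=O)c3c2OCc2ccccc2)c1)Oc1cc(OCc2ccccc2)cc(OCc2ccccc2)c1 | intermediate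
17 | (S)-3-Ar-3-[3,5-bis(benzyloxy)phenoxy]propanoic acid | OC(=O)C[C@@H](c1cc(OC(C)=O)c(OC(C)=O)c(-c2c(OCc3ccccc3)cc3oc(-c4ccc(OCc5ccccc5)cc4)cc(=O)c3c2OCc2ccccc2)c1)Oc1cc(OCc2ccccc2)cc(OCc2ccccc2)c1 | intermediate
18 | (S)-3-Ar-3-[3,5-bis(benzyloxy)phenoxy]propanoic trifluoroacetic anhydride | FC(F)(F)C(=O)OC(=O)C[C@@H](c1cc(OC(C)=O)c(OC(C)=O)c(-c2c(OCc3ccccc3)cc3oc(-c4ccc(OCc5ccccc5)cc4)cc(=O)c3c2OCc2ccccc2)c1)Oc1cc(OCc2ccccc2)cc(OCc2ccccc2)c1 | intermediate
19 | (2S)-5,7-bis(benzyloxy)-2-Ar-chroman-4-one | O=C1C[C@@H](c2cc(OC(C)=O)c(OC(C)=O)c(-c3c(OCc4ccccc4)cc4oc(-c5ccc(OCc6ccccc6)cc5)cc(=O)c4c3OCc3ccccc3)c2)Oc2cc(OCc3ccccc3)cc(OCc3ccccc3)c21 | intermediate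
20 | (2S)-2-{3,4-diacetoxy-5-[5,7-dihydroxy-2-(4-hydroxyphenyl)-4-oxo-4H-chromen-6-yl]phenyl}-5,7-dihydroxychroman-4-one | O=C1C[C@@H](c2cc(OC(C)=O)c(OC(C)=O)c(-c3c(O)cc4oc(-c5ccc(O)cc5)cc(=O)c4c3O)c2)Oc2cc(O)cc(O)c21 | intermediate
21 | (2S)-2-{3,4-dihydroxy-5-[5,7-dihydroxy-2-(4-hydroxyphenyl)-4-oxo-4H-chromen-6-yl]phenyl}-5,7-dihydroxychroman-4-one (CNP0176432.1) | O=C1C[C@@H](c2cc(O)c(O)c(-c3c(O)cc4oc(-c5ccc(O)cc5)cc(=O)c4c3O)c2)Oc2cc(O)cc(O)c21 | target

Total step count: 15.
Longest linear sequence: 13 steps (steps 1 to 3 and 6 to 15, from apigenin 1 to target 21).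

Steps most likely to fail

Step 11 (Mitsunobu etherification). The activated alcohol may undergo β-elimination across C2–C3 because the ester α-hydrogens are acidic. Inversion may be incomplete if an ion pair forms, and an acetyl group may be transferred from ring B to the phenoxide. The fallback sets out from 10 and comes back at 17, replacing steps 9 to 12 with a chain that has no acidic hydrogen next to the reacting carbon. Aldehyde 10 would undergo Keck allylation (allyltributylstannane, Ti(OiPr)4, (R)-BINOL, 4 Å molecular sieves, CH2Cl2, −20 °C) to the (R)-homoallylic alcohol F1. Mitsunobu reaction of this alcohol with phenol 14 (PPh3, DIAD, toluene, 0 °C) should give with inversion the (S)-homoallylic aryl ether F2. Lemieux–Johnson cleavage (OsO4 cat., NaIO4, 2,6-lutidine, dioxane/H2O) would shorten the alkene to the (S)-β-aryloxy aldehyde F3. Buffered Pinnick oxidation (NaClO2, NaH2PO4, excess 2-methyl-2-butene, t-BuOH/H2O) would then deliver acid 17.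

Step 13 (key ring closure). Ring A may be trifluoroacetylated by the anhydride before it is acylated intramolecularly. The liberated acid may cause migration or loss of benzyl groups, and slow heterolysis of the benzylic C2–O bond would erode the configuration. The fallback sets out from 17 and comes back at 19, keeping the C4–C4a disconnection but changing the electrophile and removing every trifluoroacetylating species. Acid 17 would be converted under neutral conditions with 1-chloro-N,N,2-trimethylprop-1-en-1-amine (CH2Cl2, 0 °C) into the (S)-acid chloride F4. This would be dissolved in 1,1,1,3,3,3-hexafluoropropan-2-ol at rt, a hydrogen-bond-donor medium known to promote intramolecular Friedel–Crafts acylation of electron-rich arenes by acid chlorides without a Lewis acid.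

Step 6 (Suzuki–Miyaura coupling). Transmetalation onto the palladium centre flanked by two benzyloxy groups may be slow, so that protodeboronation of the boronate and reductive loss of iodine from the flavone compete. The fallback sets out from 6 (with 4 as partner) and comes back at 8, exchanging boron and aqueous base for tin and fluoride. Bromide 6 would be stannylated (Me3SnSnMe3, Pd(PPh3)4, toluene, 100 °C) to the arylstannane F5. This would be joined to iodide 4 by a copper-assisted Stille coupling (Pd(PPh3)4, CuI, CsF, DMF, 50 °C), in which the more reactive arylcopper species carries the aryl group to the hindered palladium centre.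

Further compounds
F1 | step 11 | (R)-1-Ar-but-3-en-1-ol, the (R)-homoallylic alcohol | C=CC[C@@H](O)c1cc(OC(C)=O)c(OC(C)=O)c(-c2c(OCc3ccccc3)cc3oc(-c4ccc(OCc5ccccc5)cc4)cc(=O)c3c2OCc2ccccc2)c1
F2 | step 11 | (S)-1-Ar-but-3-en-1-yl 3,5-bis(benzyloxy)phenyl ether, the (S)-homoallylic aryl ether | C=CC[C@@H](c1cc(OC(C)=O)c(OC(C)=O)c(-c2c(OCc3ccccc3)cc3oc(-c4ccc(OCc5ccccc5)cc4)cc(=O)c3c2OCc2ccccc2)c1)Oc1cc(OCc2ccccc2)cc(OCc2ccccc2)c1
F3 | step 11 | (S)-3-Ar-3-[3,5-bis(benzyloxy)phenoxy]propanal, the (S)-β-aryloxy aldehyde | O=CC[C@@H](c1cc(OC(C)=O)c(OC(C)=O)c(-c2c(OCc3ccccc3)cc3oc(-c4ccc(OCc5ccccc5)cc4)cc(=O)c3c2OCc2ccccc2)c1)Oc1cc(OCc2ccccc2)cc(OCc2ccccc2)c1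
F4 | step 13 | (S)-3-Ar-3-[3,5-bis(benzyloxy)phenoxy]propanoyl chloride, the (S)-acid chloride | ClC(=O)C[C@@H](c1cc(OC(C)=O)c(OC(C)=O)c(-c2c(OCc3ccccc3)cc3oc(-c4ccc(OCc5ccccc5)cc4)cc(=O)c3c2OCc2ccccc2)c1)Oc1cc(OCc2ccccc2)cc(OCc2ccccc2)c1
F5 | step 6 | 3,4-bis(methoxymethoxy)-5-(trimethylstannyl)benzaldehyde, the arylstannane | O=Cc1cc(OCOC)c(OCOC)c([Sn](C)(C)C)c1
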